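**Remarks on the chemistry (assumptions)**
- The target is drawn as one enol tautomer of a β-triketone; the route delivers the tautomeric mixture, and the quaternary carbon (S in this drawing) is the only stereocentre.
- "d-Menthyl" means (1S,2R,5S)-5-methyl-2-(propan-2-yl)cyclohexyl. (5S)-5-(d-Menthyloxy)furan-2(5H)-one, the mirror image of the common l-menthol-derived reagent, is taken as purchasable; otherwise it is made in one operation from 5-hydroxyfuran-2(5H)-one and (+)-menthol.

**Retrosynthetic overview** (dienone ring numbered C1 = ring C=O, C2 = hexanoyl carbon, C3 and C5 = enol carbons, C4 = quaternary carbon, C6 = carbon bearing the CH2-aryl group)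
1. Last disconnection: the C6–CH2 bond of the methylene bridge, giving the monomeric acyl-triketone and the Mannich base of 2,6-dihydroxy-4-methoxyhexanophenone; the aromatic ring comes intact from phloroglucinol.
2. Key disconnection: the C2–C3 and C4–C5 bonds of the dienone ring, formed together when the lithium enolate of a chiral γ-lactone acetal (supplying C3, C4, the methyl group and the first two prenyl carbons) is acylated by 4-methoxy-6-pentyl-2-pyranone (supplying C5, C6, C1, C2 and the hexanoyl group) and the enolate released from the pyranone closes back onto the lactone carbonyl.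
3. Enabling feature: C5–C6–C1–C2 plus the hexanoyl carbonyl are a triketide, the open form of a 4-oxy-6-pentyl-2-pyranone ring whose lactone carbonyl is C5 and whose ring oxygen, once expelled, leaves an enolate at C2. C3 and C4 are the carboxyl and α-carbons of 2-methyl-4-oxobutanoic acid, whose aldehyde carbon (the future prenyl CH=) folds back as a five-membered menthyl acetal lactone that locks the enolate geometry and shields one face of C4.
4. Ring order: the carbocycle is the only ring made, and both temporary rings (pyranone, acetal lactone) are consumed as it forms. The freed aldehyde then becomes the prenyl group (Wittig), the vinylogous methyl ester is cleaved, and the bridge is made last.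

Key step: step 4

**Step 1**
Reactants: 1 4-methoxy-6-methyl-2H-pyran-2-one
Product: 2 4-methoxy-6-pentyl-2H-pyran-2-one
Conditions: LiN(i-Pr)2, THF/DMPU, −78 °C; n-BuI, −78 → −30 °C
Reagents that add atoms: 1-iodobutane, CCCCI
Why: Vinylogous (lateral) deprotonation of the 6-methyl group gives a dienolate that should be alkylated at the exocyclic carbon (enolate alkylation), and no stereocentre is formed.

**Step 2**
Reactants: 3 (5S)-5-(d-menthyloxy)furan-2(5H)-one
Product: 4 (5S)-5-(d-menthyloxy)oxolan-2-one
Conditions: H2 (1 atm), Pd/C, EtOAc, 25 °C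
Reagents that add atoms: none
Why: Heterogeneous catalytic hydrogenation should saturate the butenolide C=C without touching the acetal, whose (S) configuration is carried through unchanged.

**Step 3**
Reactants: 4 (5S)-5-(d-menthyloxy)oxolan-2-one
Product: 5 (5S)-3-methyl-5-(d-menthyloxy)oxolan-2-one (C3 epimers)
Conditions: LiN(i-Pr)2, THF, −78 °C; MeI, −78 → −40 °C
Reagents that add atoms: iodomethane, CI
Why: Lactone enolate alkylation; the new C3 centre should form mainly trans to the menthyloxy group but needs no control because it is planarised again in step 4.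

**Step 4**
Reactants: 5 (5S)-3-methyl-5-(d-menthyloxy)oxolan-2-one (C3 epimers), 2 4-methoxy-6-pentyl-2H-pyran-2-one
Product: 8 2-[(1R)-3-hexanoyl-2-hydroxy-4-methoxy-1-methyl-6-oxocyclohexa-2,4-dien-1-yl]acetaldehyde, via lithium lactone enolate 6 (not isolated), via ring-opened keto-lactone enolate 7 (not isolated)
Conditions: 5, LiN(i-Pr)2 (1.1 equiv), THF, −78 °C; add 2, −78 → −20 °C; aq NH4Cl
Reagents that add atoms: none
Why: Proposed new method: the α-carbon of lithium enolate 6 adds to the lactone carbonyl of pyranone 2, the tetrahedral intermediate opens the pyranone ring and frees the hexanoyl enolate 7, and the α-carbon of this enolate, held cis to the new ketone across the former C3=C4 double bond of the pyranone, attacks the lactone carbonyl in a Claisen (Dieckmann-type, 6-exo-trig) closure that expels the acetal oxygen, which then loses menthoxide to leave the aldehyde. The closest known reaction type is the biomimetic chain extension in which ester-stabilised carbanions are acylated by the lactone carbonyl of 4-methoxy-2-pyranones and the released enolate then closes by Claisen condensation onto the ester of the nucleophile; new here are the tetrasubstituted lactone enolate and the cyclohexadienone product. The one ring closed, the carbocycle, forms by intramolecular acyl substitution at the lactone carbonyl, and the hexanoyl position is unambiguous because only the enolate carbon released from the pyranone can reach that carbonyl through a six-membered transition state. The quaternary stereocentre is set in the first C–C bond formation: the five-membered ring fixes the enolate geometry (methyl exocyclic, future prenyl CH2 in the ring) and the (S)-acetal carbon with its menthyloxy group blocks one face, so the pyranone should enter anti to it, as electrophiles do with γ-substituted butyrolactone enolates. The step needs addition at the pyranone C2 carbonyl rather than at pyranone C4 or C6 or deprotonation of the pentyl CH2; a hard lithium enolate at −78 °C, the 4-methoxy group that deactivates C4 and C6, and the irreversible ring-opening/Claisen relay that ends in the stabilised acyl-dione enolate are what should favour it.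

**Step 5**
Reactants: 8 2-[(1R)-3-hexanoyl-2-hydroxy-4-methoxy-1-methyl-6-oxocyclohexa-2,4-dien-1-yl]acetaldehyde
Product: 9 (6R)-4-hexanoyl-5-hydroxy-3-methoxy-6-methyl-6-(3-methylbut-2-en-1-yl)cyclohexa-2,4-dien-1-one
Conditions: i-PrPPh3I (3 equiv), n-BuLi, THF, 0 °C; add 8, −78 → 25 °C
Reagents that add atoms: isopropyltriphenylphosphonium iodide, CC(C)[P+](c1ccccc1)(c1ccccc1)c1ccccc1.[I-]
Why: Wittig olefination of the aldehyde with the non-stabilised isopropylidene ylide, used in excess because the first equivalent is consumed by the acidic enol, should build the prenyl C=C (no E/Z issue) and leave the quaternary centre untouched.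

**Step 6**
Reactants: 9 (6R)-4-hexanoyl-5-hydroxy-3-methoxy-6-methyl-6-(3-methylbut-2-en-1-yl)cyclohexa-2,4-dien-1-one
Product: 10 (4S)-2-hexanoyl-3,5-dihydroxy-4-methyl-4-(3-methylbut-2-en-1-yl)cyclohexa-2,5-dien-1-one
Conditions: LiCl, DMSO, 120 °C; 1 M HCl work-up at 0 °C
Reagents that add atoms: none
Why: SN2 demethylation of the vinylogous methyl ester by chloride (Krapcho-type dealkylation, well precedented for prenylated acylphloroglucinol-type triketones) should free the enol without acid, so the prenyl group cannot cyclise onto it; the R/S label changes only because the CIP ranking changes, since no bond to the quaternary carbon is touched.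

**Step 7**
Reactants: 11 benzene-1,3,5-triol (phloroglucinol), 12 hexanoyl chloride
Product: 13 1-(2,4,6-trihydroxyphenyl)hexan-1-one
Conditions: AlCl3, PhNO2/CH2Cl2, 0 → 50 °C; aq HCl
Reagents that add atoms: none
Why: Friedel–Crafts C-acylation of the highly activated arene should stop at monoacylation because the ketone–AlCl3 complex deactivates the ring.

**Step 8**
Reactants: 13 1-(2,4,6-trihydroxyphenyl)hexan-1-one
Product: 14 1-(2,6-dihydroxy-4-methoxyphenyl)hexan-1-one
Conditions: Me2SO4 (1.0 equiv), K2CO3, acetone, reflux
Reagents that add atoms: dimethyl sulfate, COS(=O)(=O)OC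
Why: Williamson-type methylation should occur selectively at the 4-OH, the most acidic hydroxyl and the only one not hydrogen-bonded to the ketone, when one equivalent of dimethyl sulfate is used.

**Step 9**
Reactants: 14 1-(2,6-dihydroxy-4-methoxyphenyl)hexan-1-one
Product: 15 1-{3-[(dimethylamino)methyl]-2,6-dihydroxy-4-methoxyphenyl}hexan-1-one
Conditions: CH2=NMe2+ I− (1.0 equiv), MeCN, 0 → 25 °C; aq NaHCO3
Reagents that add atoms: N,N-dimethylmethyleneiminium iodide, C=[N+](C)C.[I-]
Why: Mannich aminomethylation of the electron-rich arene at one of its two equivalent free positions with a preformed iminium salt should stop at the mono-adduct when the stoichiometry is held at one equivalent.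

**Step 10**
Reactants: 15 1-{3-[(dimethylamino)methyl]-2,6-dihydroxy-4-methoxyphenyl}hexan-1-one, 10 (4S)-2-hexanoyl-3,5-dihydroxy-4-methyl-4-(3-methylbut-2-en-1-yl)cyclohexa-2,5-dien-1-one
Product: 16 (4S)-2-hexanoyl-6-[(3-hexanoyl-2,4-dihydroxy-6-methoxyphenyl)methyl]-3,5-dihydroxy-4-methyl-4-(3-methylbut-2-en-1-yl)cyclohexa-2,5-dien-1-one
Conditions: 1,4-dioxane, 100 °C
Reagents that add atoms: none
Why: Thermal loss of dimethylamine from the ortho-hydroxybenzylamine should give an ortho-quinone methide that is captured by Michael addition of the only nucleophilic carbon of triketone 10 (C6), forming the methylene bridge without affecting the quaternary stereocentre.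

**Compound list**
1 | 4-methoxy-6-methyl-2H-pyran-2-one | COC1=CC(=O)OC(C)=C1 | starting material
2 | 4-methoxy-6-pentyl-2H-pyran-2-one | CCCCCC1=CC(OC)=CC(=O)O1 | intermediate
3 | (5S)-5-{[(1S,2R,5S)-5-methyl-2-(propan-2-yl)cyclohexyl]oxy}furan-2(5H)-one | O=C1C=C[C@@H](O[C@H]2C[C@@H](C)CC[C@@H]2C(C)C)O1 | starting material
4 | (5S)-5-{[(1S,2R,5S)-5-methyl-2-(propan-2-yl)cyclohexyl]oxy}oxolan-2-one | O=C1CC[C@@H](O[C@H]2C[C@@H](C)CC[C@@H]2C(C)C)O1 | intermediate
5 | (5S)-3-methyl-5-{[(1S,2R,5S)-5-methyl-2-(propan-2-yl)cyclohexyl]oxy}oxolan-2-one, mixture of C3 epimers | O=C1C(C)C[C@@H](O[C@H]2C[C@@H](C)CC[C@@H]2C(C)C)O1 | intermediate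
6 | lithium (5S)-3-methyl-5-(d-menthyloxy)-4,5-dihydrofuran-2-olate | [Li+].[O-]C1=C(C)C[C@@H](O[C@H]2C[C@@H](C)CC[C@@H]2C(C)C)O1 | intermediate
7 | lithium (E,Z)-enolate of (3S,5S)-3-(3-methoxy-5-oxodec-2-enoyl)-3-methyl-5-(d-menthyloxy)oxolan-2-one | [Li+].O=C1[C@](C)(C(=O)/C=C(OC)\C=C(/[O-])CCCCC)C[C@@H](O[C@H]2C[C@@H](C)CC[C@@H]2C(C)C)O1 | intermediate
8 | 2-[(1R)-3-hexanoyl-2-hydroxy-4-methoxy-1-methyl-6-oxocyclohexa-2,4-dien-1-yl]acetaldehyde | CCCCCC(=O)C1=C(O)[C@@](C)(CC=O)C(=O)C=C1OC | intermediate
9 | (6R)-4-hexanoyl-5-hydroxy-3-methoxy-6-methyl-6-(3-methylbut-2-en-1-yl)cyclohexa-2,4-dien-1-one | CCCCCC(=O)C1=C(O)[C@@](C)(CC=C(C)C)C(=O)C=C1OC | intermediate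
10 | (4S)-2-hexanoyl-3,5-dihydroxy-4-methyl-4-(3-methylbut-2-en-1-yl)cyclohexa-2,5-dien-1-one | CCCCCC(=O)C1=C(O)[C@@](C)(CC=C(C)C)C(O)=CC1=O | intermediate
11 | benzene-1,3,5-triol (phloroglucinol) | Oc1cc(O)cc(O)c1 | starting material
12 | hexanoyl chloride | CCCCCC(Cl)=O | starting material
13 | 1-(2,4,6-trihydroxyphenyl)hexan-1-one | CCCCCC(=O)c1c(O)cc(O)cc1O | intermediate
14 | 1-(2,6-dihydroxy-4-methoxyphenyl)hexan-1-one | CCCCCC(=O)c1c(O)cc(OC)cc1O | intermediate
15 | 1-{3-[(dimethylamino)methyl]-2,6-dihydroxy-4-methoxyphenyl}hexan-1-one | CCCCCC(=O)c1c(O)cc(OC)c(CN(C)C)c1O | intermediate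
16 | (4S)-2-hexanoyl-6-[(3-hexanoyl-2,4-dihydroxy-6-methoxyphenyl)methyl]-3,5-dihydroxy-4-methyl-4-(3-methylbut-2-en-1-yl)cyclohexa-2,5-dien-1-one | CCCCCC(=O)C1=C(O)[C@@](C)(CC=C(C)C)C(O)=C(Cc2c(OC)cc(O)c(C(=O)CCCCC)c2O)C1=O | target

**Step count**
Total steps: 10. Longest linear sequence: 6 steps (steps 2, 3, 4, 5, 6, 10).

**Steps most likely to fail**

1. Step 4. What may go wrong: proton transfer from the pentyl CH2 of the pyranone to the lactone enolate, addition at pyranone C4 or C6 instead of the lactone carbonyl, or an incomplete Claisen closure. The fallback uses known reactions only, sets out from 5 and returns at 10.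
 - Enolate 6 is C-acylated with N-acetylimidazole anti to the menthyloxy group to give (3S,5S)-3-acetyl-3-methyl-5-(d-menthyloxy)oxolan-2-one F1.
 - The methyl-ketone enolate of F1 (LiN(i-Pr)2, 3 equiv) undergoes crossed Claisen condensation with methyl 2-(2-pentyl-1,3-dioxolan-2-yl)acetate F2, made from commercial methyl 3-oxooctanoate, ethane-1,2-diol and TsOH.
 - The dianion of the resulting β-diketone closes onto the lactone carbonyl (Dieckmann) with loss of menthol to give 2-[(1R)-2-hydroxy-1-methyl-4,6-dioxo-3-(2-pentyl-1,3-dioxolan-2-yl)cyclohex-2-en-1-yl]acetaldehyde F3.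
 - Dilute aqueous acid removes the dioxolane to give 2-[(1S)-3-hexanoyl-2,6-dihydroxy-1-methyl-4-oxocyclohexa-2,5-dien-1-yl]acetaldehyde F4, and the Wittig reaction of step 5 applied to F4 gives 10.
 - The hexanoyl carbon is masked but already in place before the ring closes, so the two sides of the quaternary carbon never become equivalent.

2. Step 5. What may go wrong: slow addition of the hindered ylide to an aldehyde that sits next to a quaternary carbon and can hide as a lactol, with enolisation instead of olefination. The fallback sets out from 8 and returns at 9. Methylenation with the unhindered ylide Ph3P=CH2 (from Ph3PCH3Br and KOt-Bu) gives (6R)-4-hexanoyl-5-hydroxy-3-methoxy-6-methyl-6-(prop-2-en-1-yl)cyclohexa-2,4-dien-1-one F5. Cross-metathesis of its allyl group with 2-methylbut-2-ene (second-generation Grubbs catalyst, CH2Cl2, 40 °C) then gives 9.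

3. Step 10. What may go wrong: self-condensation or oligomerisation of the quinone methide, and O- instead of C-alkylation of 10. The fallback sets out from 10 and returns at 16 with the roles exchanged. Triketone 10, which has a single nucleophilic carbon, is aminomethylated with N,N-dimethylmethyleneiminium iodide to give (4S)-6-[(dimethylamino)methyl]-2-hexanoyl-3,5-dihydroxy-4-methyl-4-(3-methylbut-2-en-1-yl)cyclohexa-2,5-dien-1-one F6. On warming with an excess of 14, F6 loses dimethylamine to a methylene-trione acceptor that the arene captures to give 16.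

**Further compounds**
F1 | step 4 | (3S,5S)-3-acetyl-3-methyl-5-{[(1S,2R,5S)-5-methyl-2-(propan-2-yl)cyclohexyl]oxy}oxolan-2-one | O=C1[C@](C)(C(C)=O)C[C@@H](O[C@H]2C[C@@H](C)CC[C@@H]2C(C)C)O1
F2 | step 4 | methyl 2-(2-pentyl-1,3-dioxolan-2-yl)acetate | CCCCCC1(CC(=O)OC)OCCO1
F3 | step 4 | 2-[(1R)-2-hydroxy-1-methyl-4,6-dioxo-3-(2-pentyl-1,3-dioxolan-2-yl)cyclohex-2-en-1-yl]acetaldehyde | CCCCCC2(OCCO2)C1=C(O)[C@@](C)(CC=O)C(=O)CC1=O
F4 | step 4 | 2-[(1S)-3-hexanoyl-2,6-dihydroxy-1-methyl-4-oxocyclohexa-2,5-dien-1-yl]acetaldehyde | CCCCCC(=O)C1=C(O)[C@@](C)(CC=O)C(O)=CC1=O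
F5 | step 5 | (6R)-4-hexanoyl-5-hydroxy-3-methoxy-6-methyl-6-(prop-2-en-1-yl)cyclohexa-2,4-dien-1-one | CCCCCC(=O)C1=C(O)[C@@](C)(CC=C)C(=O)C=C1OC
F6 | step 10 | (4S)-6-[(dimethylamino)methyl]-2-hexanoyl-3,5-dihydroxy-4-methyl-4-(3-methylbut-2-en-1-yl)cyclohexa-2,5-dien-1-one | CCCCCC(=O)C1=C(O)[C@@](C)(CC=C(C)C)C(O)=C(CN(C)C)C1=O
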